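The readings were generated by integration from invented constants; the scatter is artificial.

J is the product I count first in this flask: each J takes two X and one Q, whereas D, L, E and Z each hold one X and one Q.

| flask | X | Q | remark | time |
|---|---|---|---|---|
| dawn | 20 mM | 14 mM | the very flask that is asked about, followed so far |  |
| flask | 20 mM | 14.0 mM |  | 40 min |

dawn run (percent of the X charged)

| time / min | Z / % | J / % |
|---|---|---|
| 3.00 | 1.6 | 26.9 |
| 6.00 | 4.4 | 36.7 |
| 10.0 | 5.3 | 42.3 |
| 12.0 | 5.9 | 44.2 |
| 15.0 | 6.0 | 45.5 |
| 20.0 | 6.5 | 46.9 |

(scatter of a reading: 0.3 percentage points)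

- percentages count the X that a species holds: one J counts as two
- steps that have been proposed: X + Q <-> E; D <-> L; L <-> Z; X + Q -> D; X + E -> J

- share of Z in Z plus J at 40 s
- share of Z in Z plus J at 5.0 min
- share of Z in Z plus J at 40 min
- which of Z and J there is more of at 40 min

Free X minus free Q therefore stays put when D, L, E or Z form and falls by one for each J, so the J readings give it directly. At 20.0 min this flask stands at 1.31 mM of what I call the X surplus, free X minus free Q in mM.

Which reagent gives out first? The surplus began at 6.00 mM and is still positive, so I expect Q to be the limiting reagent here, with X left over.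

How much J is still to come? Its gain of the last interval is 0.437 of the one before, as read. Continuing that ratio adds 1.1 percentage points, which costs 0.109 mM of surplus, less than there is. That puts J near 48.0%.

Can Z catch it? At its pace from 12.0 min on, Z reaches 8.00% at 40 min, still less than J. With Z held or at that pace, the share at 40 min lies between 11.9% and 14.3%, so I commit to 13.1%. Early, the share is 5.61% at 3.00 min and 10.7% at 6.00 min, so straight lines give 1.25% at 40 s and 9.00% at 5.0 min.

The forecast says 1%, 9.5% and 14.5%, with J in the lead: “J stays well ahead.”

The flask gives 0.807%, 8.02% and 12.1%, with J at 48.9% and Z at 6.75%.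

    X + Q ⇌ E (K = 210 L mol⁻¹, k = 0.200 L mol⁻¹ s⁻¹)
    D ⇌ L (K = 1.10, k = 0.00450 s⁻¹)
    L ⇌ Z (K = 0.350, k = 0.00340 s⁻¹)
    X + Q → D (k = 0.320 L mol⁻¹ s⁻¹)
    X + E → J (k = 1.40 L mol⁻¹ s⁻¹)

From 1.31 mM the surplus falls to 1.11 mM at 40 min by the J count, and the free X and Q of this flask differ by 1.11 mM. In the neighbour flask charged with 3.5 mM of Q, the same count gives 75.9% of the X, and it holds 75.9% of X with Q at 0%. In this flask, at the start, the step from X + Q to D uses Q 1.6 times as fast as the forward step from X + Q to E, and at 40.0 min D stands at 17.7% and L at 19.3%.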